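The route rests on cutting the bond between the quaternary butenolide carbon C2 (bonded to ring O1, the ester carbon and C3) and the benzylic CH2 on C6 of the chroman. C2 is α to the methyl ester and, through C3=C4, γ to the lactone carbonyl C5, so its C–H precursor, a racemic 5-oxo-2,5-dihydrofuran-2-carboxylate, gives a planar aromatic furan-2-olate. A chiral ammonium ion pair benzylates this anion at C2 with the enantiopure (R)-chromanylmethyl bromide, activated by the para ring oxygen, joining both halves and setting the quaternary centre stereoconvergently in one operation. The chromanol centre comes from a Jacobsen–Katsuki epoxidation; hydrogenolysis of two benzyl ethers ends the route.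

Key step: step 8

Remark: 11 is taken as a catalogue compound, and the sense of induction of the phase-transfer catalyst in step 8 is assumed to be assignable by a test benzylation (both antipodes are sold).

Step 1
Reactants: 1 3,4-bis(benzyloxy)benzaldehyde; 2 N-acetylglycine
Product: 4 (Z)-4-[3,4-bis(benzyloxy)benzylidene]-2-methyloxazol-5(4H)-one, via 2-methyloxazol-5(4H)-one 3 (not isolated)
Conditions: Ac2O, NaOAc, 110 °C
Reagents that add atoms: none
Why: Erlenmeyer–Plöchl azlactone synthesis, in which cyclodehydration of 2 and Perkin-type condensation with the non-enolisable aldehyde should give the more stable Z-azlactone while the benzyl ethers stay inert.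

Step 2
Reactants: 4 (Z)-4-[3,4-bis(benzyloxy)benzylidene]-2-methyloxazol-5(4H)-one
Product: 6 3-[3,4-bis(benzyloxy)phenyl]-2-oxopropanoic acid, via (Z)-2-acetamido-3-[3,4-bis(benzyloxy)phenyl]acrylic acid 5 (not isolated)
Conditions: acetone/H2O, reflux; then 1 M HCl, dioxane, reflux
Reagents that add atoms: water, O
Why: Stepwise azlactone hydrolysis (ring opening to the dehydroamino acid, then acid hydrolysis of the enamide) is the classical arylpyruvic acid synthesis, and aryl benzyl ethers should tolerate dilute aqueous HCl.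

Step 3
Reactants: 6 3-[3,4-bis(benzyloxy)phenyl]-2-oxopropanoic acid; 7 methyl glyoxylate
Product: 9 methyl 3-[3,4-bis(benzyloxy)phenyl]-4-hydroxy-5-oxo-2,5-dihydrofuran-2-carboxylate (racemic), via open-chain aldol adduct 8 (not isolated)
Conditions: Et3N, THF, 0 °C to rt; then 2 M HCl
Reagents that add atoms: none
Why: Crossed aldol addition of the arylpyruvate enolate (benzylic carbon) to the far more electrophilic, non-enolisable glyoxylate, then acid-induced lactonisation of the γ-hydroxy-α-keto acid to the enolised α-keto lactone (isotetronic acid synthesis); the C2 centre formed here is racemic and is erased in step 8.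

Step 4
Reactants: 9 methyl 3-[3,4-bis(benzyloxy)phenyl]-4-hydroxy-5-oxo-2,5-dihydrofuran-2-carboxylate
Product: 10 methyl 3-[3,4-bis(benzyloxy)phenyl]-4-methoxy-5-oxo-2,5-dihydrofuran-2-carboxylate (racemic)
Conditions: TMSCHN2, toluene/MeOH, 0 °C
Reagents that add atoms: trimethylsilyldiazomethane, C[Si](C)(C)C=[N+]=[N-]
Why: Diazoalkane O-methylation of the acidic enol (proton transfer, then SN2 on the methyldiazonium ion) needs no base, so the acidic C2–H should stay untouched.

Step 5
Reactants: 11 methyl 2,2-dimethyl-2H-chromene-6-carboxylate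
Product: 12 methyl (1aR,7bR)-2,2-dimethyl-1a,7b-dihydro-2H-oxireno[2,3-c]chromene-6-carboxylate, the (3R,4R)-3,4-epoxychroman
Conditions: (R,R)-Mn(salen)Cl [(R,R)-N,N'-bis(3,5-di-tert-butylsalicylidene)-1,2-cyclohexanediaminomanganese(III) chloride] (3 mol%), 4-phenylpyridine N-oxide, aq. NaOCl (pH 11.3), CH2Cl2, 0 °C
Reagents that add atoms: sodium hypochlorite, [Na+].[O-]Cl
Why: Jacobsen–Katsuki epoxidation, for which 2,2-dimethylchromenes are the best substrate class; the (R,R) catalyst is expected to deliver oxygen to the face that gives the (3R,4R)-epoxide, which fixes the later carbinol centre C3.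

Step 6
Reactants: 12 methyl (1aR,7bR)-2,2-dimethyl-1a,7b-dihydro-2H-oxireno[2,3-c]chromene-6-carboxylate
Product: 14 (R)-6-(hydroxymethyl)-2,2-dimethylchroman-3-ol, via epoxy alcohol 13 (not isolated)
Conditions: LiAlH4, THF, 0 °C to 40 °C
Reagents that add atoms: none
Why: LiAlH4 reduces the ester and then opens the epoxide by hydride SN2 attack at the benzylic C4 (C3 is neopentylic, shielded by the gem-dimethyl group), so the C3–O bond and its (R) configuration are retained.

Step 7
Reactants: 14 (R)-6-(hydroxymethyl)-2,2-dimethylchroman-3-ol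
Product: 15 (R)-6-(bromomethyl)-2,2-dimethylchroman-3-ol
Conditions: CBr4, PPh3, CH2Cl2, 0 °C; used directly
Reagents that add atoms: carbon tetrabromide, BrC(Br)(Br)Br
Why: Appel bromination should select the primary benzylic alcohol over the hindered neopentylic secondary alcohol, whose stereocentre is not involved.

Step 8
Reactants: 10 methyl 3-[3,4-bis(benzyloxy)phenyl]-4-methoxy-5-oxo-2,5-dihydrofuran-2-carboxylate (racemic); 15 (R)-6-(bromomethyl)-2,2-dimethylchroman-3-ol
Product: 17 methyl (S)-3-[3,4-bis(benzyloxy)phenyl]-2-{[(R)-3-hydroxy-2,2-dimethylchroman-6-yl]methyl}-4-methoxy-5-oxo-2,5-dihydrofuran-2-carboxylate, via potassium furan-2-olate 16 (not isolated)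
Conditions: 3,4,5-trifluorophenyl-NAS bromide (N-spiro binaphthyl ammonium salt, 3 mol%; the antipode that gives 17), K2CO3 (s), toluene, −20 °C
Reagents that add atoms: none
Why: Proposed new method: Solid K2CO3 removes the C2–H of 10 (α to the ester, γ to the lactone carbonyl), both enantiomers giving the same planar aromatic furan-2-olate 16, which enters toluene as a tight ion pair with the C2-symmetric ammonium cation and attacks the benzylic bromide 15 in an SN2 step. The closest known reaction type is the chiral ammonium phase-transfer benzylation of cyclic β-keto esters, 3-substituted oxindoles and other flat stabilised enolates to quaternary centres, together with the γ-selective reactions of butenolide dienolates and 2-silyloxyfurans. No ring is closed. The new quaternary centre C2 is set by the catalyst, which should shield one enantiotopic face of the flat anion (the remote chromanol centre of 15 has no influence), so the step is stereoconvergent; the catalyst antipode that gives (S) is fixed in a test run. The step needs C2- over C4- and O-alkylation: C2 is the dienolate terminus and is expected to carry the largest HOMO coefficient, attack there restores the conjugated α-methoxy-β-aryl butenolide, and a soft benzylic bromide activated by the para oxygen in toluene favours C–C bond formation. Solid carbonate at low temperature should spare the lactone, the methyl ester and the free secondary alcohol.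

Step 9
Reactants: 17 methyl (S)-3-[3,4-bis(benzyloxy)phenyl]-2-{[(R)-3-hydroxy-2,2-dimethylchroman-6-yl]methyl}-4-methoxy-5-oxo-2,5-dihydrofuran-2-carboxylate
Product: 18 methyl (S)-3-(3,4-dihydroxyphenyl)-2-{[(R)-3-hydroxy-2,2-dimethylchroman-6-yl]methyl}-4-methoxy-5-oxo-2,5-dihydrofuran-2-carboxylate
Conditions: H2 (1 atm), 10% Pd/C, EtOAc/MeOH, rt
Reagents that add atoms: none
Why: Hydrogenolysis of the two aryl benzyl ethers, under which the tetrasubstituted butenolide alkene, the quaternary allylic lactone C–O bond and both stereocentres are not expected to react.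

Compound list
1 | 3,4-bis(benzyloxy)benzaldehyde | O=Cc1ccc(OCc2ccccc2)c(OCc2ccccc2)c1 | starting material
2 | N-acetylglycine | CC(=O)NCC(=O)O | starting material
3 | 2-methyloxazol-5(4H)-one (formed in the flask) | CC1=NCC(=O)O1 | intermediate
4 | (Z)-4-[3,4-bis(benzyloxy)benzylidene]-2-methyloxazol-5(4H)-one | CC1=N/C(=C\c2ccc(OCc3ccccc3)c(OCc3ccccc3)c2)C(=O)O1 | intermediate
5 | (Z)-2-acetamido-3-[3,4-bis(benzyloxy)phenyl]acrylic acid (formed in the flask) | CC(=O)N/C(=C\c1ccc(OCc2ccccc2)c(OCc2ccccc2)c1)C(=O)O | intermediate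
6 | 3-[3,4-bis(benzyloxy)phenyl]-2-oxopropanoic acid | O=C(O)C(=O)Cc1ccc(OCc2ccccc2)c(OCc2ccccc2)c1 | intermediate
7 | methyl glyoxylate | COC(=O)C=O | starting material
8 | 3-[3,4-bis(benzyloxy)phenyl]-4-hydroxy-5-methoxy-2,5-dioxopentanoic acid, open-chain aldol adduct (stereoisomer mixture, formed in the flask) | COC(=O)C(O)C(c1ccc(OCc2ccccc2)c(OCc2ccccc2)c1)C(=O)C(=O)O | intermediate
9 | methyl 3-[3,4-bis(benzyloxy)phenyl]-4-hydroxy-5-oxo-2,5-dihydrofuran-2-carboxylate (racemic) | COC(=O)C1OC(=O)C(O)=C1c1ccc(OCc2ccccc2)c(OCc2ccccc2)c1 | intermediate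
10 | methyl 3-[3,4-bis(benzyloxy)phenyl]-4-methoxy-5-oxo-2,5-dihydrofuran-2-carboxylate (racemic) | COC(=O)C1OC(=O)C(OC)=C1c1ccc(OCc2ccccc2)c(OCc2ccccc2)c1 | intermediate
11 | methyl 2,2-dimethyl-2H-chromene-6-carboxylate | COC(=O)c1ccc2c(c1)C=CC(C)(C)O2 | starting material
12 | methyl (1aR,7bR)-2,2-dimethyl-1a,7b-dihydro-2H-oxireno[2,3-c]chromene-6-carboxylate, the (3R,4R)-3,4-epoxychroman | COC(=O)c1ccc2c(c1)[C@H]1O[C@H]1C(C)(C)O2 | intermediate
13 | [(1aR,7bR)-2,2-dimethyl-1a,7b-dihydro-2H-oxireno[2,3-c]chromen-6-yl]methanol (formed in the flask) | OCc1ccc2c(c1)[C@H]1O[C@H]1C(C)(C)O2 | intermediate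
14 | (R)-6-(hydroxymethyl)-2,2-dimethylchroman-3-ol | OCc1ccc2c(c1)C[C@@H](O)C(C)(C)O2 | intermediate
15 | (R)-6-(bromomethyl)-2,2-dimethylchroman-3-ol | BrCc1ccc2c(c1)C[C@@H](O)C(C)(C)O2 | intermediate
16 | potassium 4-[3,4-bis(benzyloxy)phenyl]-3-methoxy-5-(methoxycarbonyl)furan-2-olate (achiral, ion-paired with the chiral ammonium cation in toluene, formed in the flask) | COC(=O)c1oc([O-])c(OC)c1-c1ccc(OCc2ccccc2)c(OCc2ccccc2)c1.[K+] | intermediate
17 | methyl (S)-3-[3,4-bis(benzyloxy)phenyl]-2-{[(R)-3-hydroxy-2,2-dimethylchroman-6-yl]methyl}-4-methoxy-5-oxo-2,5-dihydrofuran-2-carboxylate | COC(=O)[C@@]1(Cc2ccc3c(c2)C[C@@H](O)C(C)(C)O3)OC(=O)C(OC)=C1c1ccc(OCc2ccccc2)c(OCc2ccccc2)c1 | intermediate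
18 | methyl (S)-3-(3,4-dihydroxyphenyl)-2-{[(R)-3-hydroxy-2,2-dimethylchroman-6-yl]methyl}-4-methoxy-5-oxo-2,5-dihydrofuran-2-carboxylate | COC(=O)[C@@]1(Cc2ccc3c(c2)C[C@@H](O)C(C)(C)O3)OC(=O)C(OC)=C1c1ccc(O)c(O)c1 | target

Total step count: 9. Longest linear sequence: 6 steps (steps 1, 2, 3, 4, 8, 9); the chroman branch (steps 5–7) joins at step 8.

Steps most likely to fail

Step 8 (Proposed new method). The benzylation may take place at C4 or at the enolate oxygen instead of C2, or the ammonium cation may discriminate the two faces of the flat furanolate poorly. The fallback uses known chemistry and sets out from 10 and 15. Silylation of 10 (TBSOTf, Et3N, CH2Cl2) should give the 2-silyloxyfuran methyl 3-[3,4-bis(benzyloxy)phenyl]-5-(tert-butyldimethylsilyloxy)-4-methoxyfuran-2-carboxylate F1. Silver trifluoroacetate-promoted alkylation of F1 with 15 (CH2Cl2, −78 °C to 0 °C) is the known SN1-type γ-alkylation of 2-silyloxyfurans and should give 17 together with its C2 epimer, methyl (R)-3-[3,4-bis(benzyloxy)phenyl]-2-{[(R)-3-hydroxy-2,2-dimethylchroman-6-yl]methyl}-4-methoxy-5-oxo-2,5-dihydrofuran-2-carboxylate F2. Because the chromanol centre is fixed, the two are diastereomers and would be separated by preparative HPLC; the route is rejoined at 17.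

Step 3. Self-aldol of the arylpyruvate, retro-aldol cleavage or oligomerisation of the glyoxylate may compete under amine base. The fallback sets out from 6: bis-silylation (TMSCl, Et3N) to trimethylsilyl (Z)-3-[3,4-bis(benzyloxy)phenyl]-2-(trimethylsilyloxy)acrylate F3, Mukaiyama aldol addition to 7 (BF3·OEt2, CH2Cl2, −78 °C), then aqueous HCl, which should desilylate and lactonise to 9, where the route is rejoined.

Step 9. Over-reduction may occur before both benzyl ethers are gone, either by hydrogenolysis of the allylic lactone C–O bond or by saturation of the enol-ether double bond. The fallback sets out from 17 and replaces hydrogenolysis by non-reductive Lewis-acid debenzylation (BCl3, pentamethylbenzene as cation scavenger, CH2Cl2, −78 °C), which should lead directly to 18 without new intermediates.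

Further compounds
F1 | step 8 | methyl 3-[3,4-bis(benzyloxy)phenyl]-5-(tert-butyldimethylsilyloxy)-4-methoxyfuran-2-carboxylate | COC(=O)c1oc(O[Si](C)(C)C(C)(C)C)c(OC)c1-c1ccc(OCc2ccccc2)c(OCc2ccccc2)c1
F2 | step 8 | methyl (R)-3-[3,4-bis(benzyloxy)phenyl]-2-{[(R)-3-hydroxy-2,2-dimethylchroman-6-yl]methyl}-4-methoxy-5-oxo-2,5-dihydrofuran-2-carboxylate | COC(=O)[C@]1(Cc2ccc3c(c2)C[C@@H](O)C(C)(C)O3)OC(=O)C(OC)=C1c1ccc(OCc2ccccc2)c(OCc2ccccc2)c1
F3 | step 3 | trimethylsilyl (Z)-3-[3,4-bis(benzyloxy)phenyl]-2-(trimethylsilyloxy)acrylate | C[Si](C)(C)OC(=O)/C(O[Si](C)(C)C)=C/c1ccc(OCc2ccccc2)c(OCc2ccccc2)c1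
F0 | step 9 | none | none
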